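If alder still holds 50.8 mM of substrate at its last reading, with 150 mM of partner charged, and cedar, with target added, reads 51.3 mM at its last reading, we ask where the partner goes.

| flask | substrate | partner | catalyst | target | time |
|---|---|---|---|---|---|
| alder | 100 mM | 150 mM | 3.00 mM |  |  |
| cedar | 100 mM | 150 mM | 3.00 mM | 30.0 mM |  |
| elm | 150 mM | 150 mM | 3.00 mM |  |  |
| larch | 100 mM | 75.0 mM | 6.00 mM |  | 44 min |

| run | time / min | [substrate] / mM |
|---|---|---|
| alder run | 1.8 | 85.1 |
| alder run | 2.8 | 80.3 |
| alder run | 4.4 | 74.9 |
| alder run | 7.0 | 68.7 |
| alder run | 11 | 62.5 |
| alder run | 18 | 57.2 |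
| alder run | 28 | 53.4 |
| alder run | 44 | 50.8 |
| cedar run | 1.8 | 85.0 |
| cedar run | 2.8 | 80.4 |
| cedar run | 4.4 | 74.4 |
| cedar run | 7.0 | 68.5 |
| cedar run | 11 | 62.4 |
| cedar run | 18 | 56.8 |
| cedar run | 28 | 53.2 |
| cedar run | 44 | 51.3 |
| elm run | 1.8 | 130.9 |
| elm run | 2.8 | 124.5 |
| elm run | 4.4 | 117.5 |
| elm run | 7.0 | 110.1 |
| elm run | 11 | 103.3 |
| elm run | 18 | 97.4 |
| elm run | 28 | 94.0 |
| elm run | 44 | 92.3 |

(each reading ± 0.3 mM)

1. order of the initial rate in [substrate], near the charge of the alder run, the rate being that where two percent of its substrate are target (one fixed amount of target, the same in the runs compared)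
2. substrate in the larch run at 44 min, as a share of the substrate charged

- Overall: substrate + partner -> target, with catalyst as catalyst.
- Constant volume, constant temperature.
- Readings of a species count what is bound in complexes too.
- "The second partner" is partner.
- An order is taken over about fifteen percent of the charge, up and down.

We suppose that partner has two fates: it turns into target, first order in partner and in catalyst, or it is lost, second order in partner. Integrating over a partner charge Rc gives target made P = A·ln(1 + Rc/A), which we solve by putting each answer back into A = P/ln(1 + Rc/A). Alder's last reading, taken as its end, gives P = 49.2 mM. Starting from 24.6 mM, the first round returns 25.1 mM. One more round gives the crossover level A, the partner concentration at which target-making and loss run equally fast, 25.3 mM.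

With 6.00 mM of catalyst against 3.00 mM, and substrate taken to span a similar range, larch has A = 50.7 mM. Then P = 46.0 mM, which leaves 54.0% of its substrate. The first readings of elm and alder give an order in substrate of 0.612.

The forecast differs from both figures: it gave an order of 0.85 (0.6 to 1.1) and 40% (32% to 50%) for larch, reasoning that “The catalyst must be dying”.

The simulation gives an order of 0.66 and 56.3%, so larch turned 43.7 mM of substrate.

    catalyst + substrate ⇌ catalyst-substrate complex, settled at all times (20.80 L mol⁻¹)
    catalyst-substrate complex + partner ⇌ ternary complex, settled at all times (1.420 L mol⁻¹)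
    ternary complex → target + catalyst (18.00 min⁻¹)
    2 partner → lost reagent (1.350 L mol⁻¹ min⁻¹)
    substrate + partner → target (0.3510 L mol⁻¹ min⁻¹)

The turning of two partner into lost reagent is the reason larch keeps this much substrate: the larch run without that turning leaves 27.3% instead of 56.3%. In that run A has no finite value, so the rule gives P = Rc, with partner as the limiting reagent, and leaves 25.0%. For elm, whose rate over alder's is 1.3, we scale A by that ratio to 33.0 mM, and the rule leaves 93.4 mM of substrate, where its last reading is 92.3 mM.

The data come from a simulation with constants of no real substance; noise was put on by code.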